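The vessel is closed, stirred and isothermal, and the flasks below share their charges of free base, protonated nucleophile and protic impurity; they differ in electrophile.

| flask | electrophile | free base | protonated nucleophile | protic impurity | remark | time |
|---|---|---|---|---|---|---|
| epsilon | 0.015 M | 0.40 M | 0.36 M | 0.12 M | run made earlier |  |
| eta | 0.27 M | 0.40 M | 0.36 M | 0.12 M | run made earlier |  |
| west | 0.025 M | 0.400 M | 0.360 M | 0.120 M |  | 6.0 min |
| north | 0.050 M | 0.400 M | 0.360 M | 0.120 M |  | 6.0 min |
| south-east | 0.10 M | 0.400 M | 0.360 M | 0.120 M |  | 6.0 min |
| north-east | 0.20 M | 0.400 M | 0.360 M | 0.120 M |  | 6.0 min |
| south-west | 0.40 M | 0.400 M | 0.360 M | 0.120 M |  | 6.0 min |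

| run | time / min | product / % | electrophile / % |
|---|---|---|---|
| epsilon | 0.833 | 10.6 | 89.4 |
| epsilon | 2.00 | 19.8 | 80.1 |
| epsilon | 4.00 | 33.0 | 69.8 |
| epsilon | 6.00 | 37.9 | 62.6 |
| eta | 0.500 | 5.8 | 95.4 |
| eta | 1.00 | 9.5 | 88.4 |
| eta | 2.50 | 18.8 | 80.1 |
| eta | 6.00 | 28.7 | 70.6 |

(scatter of a reading: 1 percentage point)

- the earlier runs were read with a standard deviation of 1 percentage point
- a reading or a percentage of product counts all its forms, free or not
- the concentration of product that is asked is that of its free form alone
- "hardly changes" means that all values lie within two and a half points (for a concentration: within two and a half percent of the largest)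

- [product] (only what is free in solution) at the end for west, north, south-east, north-east, south-west, in this order
- the shape of the row from first to last (rises all the way / falls, then rises / hardly changes / rises, then falls / falls all the way)

1. At 6.00 min epsilon reads 37.9% product and eta reads 28.7%. The gap is 9.2 percentage points and the scatter 1 point per reading, so I treat the drop in yield as real.

2. I take two extremes for south-west, whose charge stands above eta's. If it kept eta's yield, it would hold 0.115 M. If it kept eta's amount, it would hold 0.0775 M. From epsilon to eta the amount climbs from 0.00568 M to 0.0775 M while the yield sinks, so I place south-west between the two extremes.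

3. The drop is smaller than epsilon's yield, so I reckon the correction and nothing else. Dividing the gap by the difference in charge gives 0.361 /M, the yield penalty: the fraction of yield at 6.00 min lost for each molar of extra electrophile. A flask's yield is then epsilon's yield minus the penalty times its extra charge, and its product is that yield times its charge.

4. My row is 0.00938 M, 0.0183 M, 0.0348 M, 0.0625 M and 0.0960 M, rising from first to last. I count all product as free, which the readings cannot test. The last point lies between the extremes, but its charge stands beyond eta's, so it is an extrapolation.

5. The forecast, which gives 0.0039 M, 0.0077 M, 0.0155 M, 0.032 M and 0.064 M (rises all the way), stands below my row on the ground that “Free product is roughly 40–55% of total product”.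

6. The flask gives 0.00928 M, 0.0182 M, 0.0347 M, 0.0633 M and 0.106 M: rises all the way.

    crystals ⇌ product, rate k1*(cs1 - [product]) while solid is left; crystals form when [product] > cs1 (solubility = 0.320 M, k = 11.5 /min)
    nucleophile + acid set free ⇌ protonated nucleophile, settled at all times (K = 556 /M)
    electrophile + nucleophile → acid set free + product (k = 0.657 /M/min)
    acid set free + free base ⇌ salt of the base, settled at all times (K = 1200 /M)
    protic impurity + free base → quenched reagent (k = 0.971 /M/min)
    2 nucleophile → homo dimer (k = 0.947 /M/min)

The penalty put north-east at 0.0625 M beside its 0.0633 M, and south-west at 0.0960 M beside its 0.106 M. Crystals stand at 0% in south-west and make no difference, so its product is free. The largest single effect on [product] in south-west is the joining of acid set free and free base to salt of the base, both ways: with that joining taken away, south-west ends at 0.0226 M instead of 0.106 M.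

Readings and results stem from a simulated flask from invented constants, and the scatter is random.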